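**Strategy.** The target is a diaryl ether of two 4-nerolidylcatechol units of opposite configuration (ring A side R, ring B side S). Each quaternary C3 carries the C1=C2 vinyl group and a chain that starts with C4–C5, so C2 and C4 are treated as the two enantiotopic olefinic carbons of an achiral 3-aryl-3-methylcyclopropene. One ruthenium-catalysed enantioselective ring-opening/cross-metathesis with butyl vinyl ether opens the strained ring, creates C1=C2 and C4=C5 and fixes C3. The enol ether is then the C5 handle for a Negishi coupling. Mirror-image catalysts serve rings A and B, which are joined by an Ullmann ether coupling.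

Key step: step 8

**Remarks on the chemistry (assumptions)**
- Ring A carries its ether oxygen on C3 next to a free C4–OH, so a doubly MOM-protected catechol cannot supply it as one defined phenol. Ring A is therefore built from 4′-hydroxyacetophenone, and its C3 oxygen is introduced late by MOM-directed lithiation–borylation–oxidation, which is regiochemically unambiguous. Ring B keeps the bis-MOM catechol, whose C5 is iodinated for the ether coupling.
- L* is an enantiopure bidentate imidazolinylidene bearing an N-bound 2′-oxido-1,1′-binaphthyl arm (NHC–aryloxide). Which antipode gives (R)-13 is assumed to be settled in a first run by correlation of alcohol 15; that antipode is used in step 8 and its mirror image (ent-L*) in step 18.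
- The CIP descriptor at C3 changes when the enol ether arm is hydrolysed (R to S in the ring B series, S to R in the ring A series), although no bond to C3 is touched.

**C9 alkenyl iodide**

Step 1
Reactants: 1 6-methylhept-5-en-2-one
Product: 3 6-methylhept-5-en-1-yne, via diethyl enol phosphate 2 (not isolated)
Conditions: LiN(i-Pr)2 (1.05 equiv), THF, −78 °C; ClP(O)(OEt)2, −78 °C → rt; LiN(i-Pr)2 (2.3 equiv), −78 °C → rt; H2O
Reagents that add atoms: none
Why: Kinetic deprotonation on the methyl side, O-phosphorylation and base-induced elimination of the enol phosphate (Negishi methyl ketone-to-alkyne conversion) should give the terminal alkyne without touching the trisubstituted alkene.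

Step 2
Reactants: 3 6-methylhept-5-en-1-yne
Product: 5 (1E)-1-iodo-2,6-dimethylhepta-1,5-diene, via alkenyldimethylalane 4 (not isolated)
Conditions: AlMe3 (2 equiv), Cp2ZrCl2 (0.25 equiv), CH2Cl2, 0 °C → rt; then I2, THF, −30 → 0 °C
Reagents that add atoms: trimethylaluminium, C[Al](C)C; iodine, II
Why: Zirconium-catalysed syn-carboalumination (Negishi) puts methyl on the internal and aluminium on the terminal carbon cis to each other, and iodinolysis with retention should give the E alkenyl iodide.

**Ring B series**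

Step 3
Reactants: 6 3′,4′-dihydroxyacetophenone
Product: 7 3′,4′-bis(methoxymethoxy)acetophenone
Conditions: MOMCl (2.5 equiv), i-Pr2NEt (3 equiv), CH2Cl2, 0 °C → rt
Reagents that add atoms: chloromethyl methyl ether, COCCl
Why: Williamson-type O-alkylation of both phenols by the reactive α-chloro ether gives base-stable MOM acetals that later direct ortho-lithiation.

Step 4
Reactants: 7 3′,4′-bis(methoxymethoxy)acetophenone
Product: 8 1,2-bis(methoxymethoxy)-4-(prop-1-en-2-yl)benzene
Conditions: Ph3PCH3Br, KOt-Bu, THF, 0 °C → rt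
Reagents that add atoms: methyltriphenylphosphonium bromide, C[P+](c1ccccc1)(c1ccccc1)c1ccccc1.[Br-]
Why: Wittig methylenation of the aryl methyl ketone with the unstabilised ylide gives the 1,1-disubstituted styrene, the MOM ethers being inert to base.

Step 5
Reactants: 8 1,2-bis(methoxymethoxy)-4-(prop-1-en-2-yl)benzene
Product: 9 4-(2,2-dibromo-1-methylcyclopropyl)-1,2-bis(methoxymethoxy)benzene (racemic)
Conditions: CHBr3, 50% aq NaOH, BnEt3NCl (cat.), CH2Cl2, rt
Reagents that add atoms: bromoform, BrC(Br)Br
Why: Makosza phase-transfer generation of dibromocarbene and its [2+1] cycloaddition to the electron-rich styrene double bond give the gem-dibromocyclopropane as a racemate whose stereocentre is erased in step 7.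

Step 6
Reactants: 9 4-(2,2-dibromo-1-methylcyclopropyl)-1,2-bis(methoxymethoxy)benzene
Product: 10 4-(2-bromo-1-methylcyclopropyl)-1,2-bis(methoxymethoxy)benzene (racemic, cis/trans mixture)
Conditions: EtMgBr (1.3 equiv), Ti(Oi-Pr)4 (5 mol%), Et2O, rt
Reagents that add atoms: none
Why: Titanium-catalysed hydrodebromination of gem-dibromocyclopropanes by ethylmagnesium bromide stops at the monobromide, and the diastereomer mixture is harmless because both isomers eliminate in the next step.

Step 7
Reactants: 10 4-(2-bromo-1-methylcyclopropyl)-1,2-bis(methoxymethoxy)benzene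
Product: 11 3-[3,4-bis(methoxymethoxy)phenyl]-3-methylcyclopropene
Conditions: KOt-Bu, DMSO, rt
Reagents that add atoms: none
Why: Base-induced 1,2-dehydrobromination gives the achiral 3,3-disubstituted cyclopropene, which has no C3 hydrogen and so should resist ene dimerisation.

Step 8
Reactants: 11 3-[3,4-bis(methoxymethoxy)phenyl]-3-methylcyclopropene; 12 butyl vinyl ether
Product: 13 4-[(1Z,3R)-1-butoxy-3-methylpenta-1,4-dien-3-yl]-1,2-bis(methoxymethoxy)benzene
Conditions: Ru(=CH-C6H4-2-Oi-Pr)(I)(L*) (2–5 mol%), 12 (10 equiv), THF, 22 °C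
Reagents that add atoms: none
Why: The butoxymethylidene Ru=CH(OBu), formed from the precatalyst and 12, adds across the strained ring double bond in a [2+2] cycloaddition on the face syn to the small methyl group, cycloreversion of the ruthenacyclobutane opens the ring to an alkylidene next to C3 that already carries the C4=C5 enol ether, and metathesis of that alkylidene with a second molecule of 12 leaves the C1=C2 vinyl group and returns Ru=CH(OBu). The closest known reaction type is the catalytic enantioselective ring-opening/cross-metathesis of 3-aryl-3-methylcyclopropenes with enol ethers at stereogenic-at-metal ruthenium NHC–aryloxide carbenes. No ring is closed. The C3 stereocentre is set under catalyst control: the enantiopure bidentate ligand L* fixes the configuration at ruthenium and so decides which enantiotopic olefinic carbon bonds to the carbene carbon (becoming C4) and which to the metal (becoming C2). The step needs enantiotopic-group selectivity and a single clean opening; the large aryl/methyl size difference at C3, the irreversible release of cyclopropene strain and the inertness of the hindered 1,4-diene product should secure these, and the enol ether geometry is irrelevant because step 9 hydrolyses it.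

Step 9
Reactants: 13 4-[(1Z,3R)-1-butoxy-3-methylpenta-1,4-dien-3-yl]-1,2-bis(methoxymethoxy)benzene
Product: 15 (3S)-3-[3,4-bis(methoxymethoxy)phenyl]-3-methylpent-4-en-1-ol, via pentenal 14 (not isolated)
Conditions: 0.5 M aq HCl, THF, 0 °C; then NaHCO3, NaBH4, MeOH, 0 °C
Reagents that add atoms: water, O
Why: Enol ether hydrolysis in cold dilute acid is far faster than cleavage of aryl MOM acetals, and immediate borohydride reduction of the β-quaternary aldehyde avoids its handling, the stereocentre being untouched.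

Step 10
Reactants: 15 (3S)-3-[3,4-bis(methoxymethoxy)phenyl]-3-methylpent-4-en-1-ol
Product: 16 4-[(3S)-5-iodo-3-methylpent-1-en-3-yl]-1,2-bis(methoxymethoxy)benzene
Conditions: PPh3, I2, imidazole, CH2Cl2, 0 °C → rt
Reagents that add atoms: iodine, II
Why: Appel-type iodination (Garegg–Samuelsson conditions) converts the unhindered primary alcohol by SN2 displacement of the oxyphosphonium group, the imidazole buffer protecting the MOM acetals.

Step 11
Reactants: 16 4-[(3S)-5-iodo-3-methylpent-1-en-3-yl]-1,2-bis(methoxymethoxy)benzene; 5 (1E)-1-iodo-2,6-dimethylhepta-1,5-diene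
Product: 18 1,2-bis(methoxymethoxy)-4-[(3S,6E)-3,7,11-trimethyldodeca-1,6,10-trien-3-yl]benzene, via alkylzinc iodide 17 (not isolated)
Conditions: Zn dust (activated with BrCH2CH2Br, Me3SiCl), THF, 40 °C; then 5 (1.3 equiv), PdCl2(dppf) (5 mol%), THF, rt → 45 °C
Reagents that add atoms: none
Why: Zinc insertion into the primary C–I bond and palladium-catalysed Negishi sp3–sp2 cross-coupling with the alkenyl iodide, which keeps the E geometry of 5, should form the C5–C6 bond, the dppf ligand favouring reductive elimination over β-hydride elimination.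

Step 12
Reactants: 18 1,2-bis(methoxymethoxy)-4-[(3S,6E)-3,7,11-trimethyldodeca-1,6,10-trien-3-yl]benzene
Product: 20 1-iodo-2,3-bis(methoxymethoxy)-5-[(3S,6E)-3,7,11-trimethyldodeca-1,6,10-trien-3-yl]benzene, via aryllithium 19 (not isolated)
Conditions: n-BuLi (1.3 equiv), THF, 0 °C; then ICH2CH2I, −78 °C → rt
Reagents that add atoms: 1,2-diiodoethane, ICCI
Why: Directed ortho-metalation by the C4 OMOM group should occur at C5, the only OMOM-flanked position not shielded by the quaternary carbon, and iodination with 1,2-diiodoethane spares the alkenes.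

**Ring A series**

Step 13
Reactants: 21 4′-hydroxyacetophenone
Product: 22 4′-(methoxymethoxy)acetophenone
Conditions: MOMCl (1.3 equiv), i-Pr2NEt (1.5 equiv), CH2Cl2, 0 °C → rt
Reagents that add atoms: chloromethyl methyl ether, COCCl
Why: Williamson-type O-alkylation of the single phenol gives the MOM acetal that serves as protecting and ortho-directing group.

Step 14
Reactants: 22 4′-(methoxymethoxy)acetophenone
Product: 23 1-(methoxymethoxy)-4-(prop-1-en-2-yl)benzene
Conditions: Ph3PCH3Br, KOt-Bu, THF, 0 °C → rt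
Reagents that add atoms: methyltriphenylphosphonium bromide, C[P+](c1ccccc1)(c1ccccc1)c1ccccc1.[Br-]
Why: Wittig methylenation of the aryl methyl ketone gives the styrene as in step 4.

Step 15
Reactants: 23 1-(methoxymethoxy)-4-(prop-1-en-2-yl)benzene
Product: 24 1-(2,2-dibromo-1-methylcyclopropyl)-4-(methoxymethoxy)benzene (racemic)
Conditions: CHBr3, 50% aq NaOH, BnEt3NCl (cat.), CH2Cl2, rt
Reagents that add atoms: bromoform, BrC(Br)Br
Why: Phase-transfer dibromocarbene [2+1] cycloaddition to the styrene double bond proceeds as in step 5, the racemic stereocentre being erased in step 17.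

Step 16
Reactants: 24 1-(2,2-dibromo-1-methylcyclopropyl)-4-(methoxymethoxy)benzene
Product: 25 1-(2-bromo-1-methylcyclopropyl)-4-(methoxymethoxy)benzene (racemic, cis/trans mixture)
Conditions: EtMgBr (1.3 equiv), Ti(Oi-Pr)4 (5 mol%), Et2O, rt
Reagents that add atoms: none
Why: Titanium-catalysed hydrodebromination by ethylmagnesium bromide stops at the monobromide as in step 6.

Step 17
Reactants: 25 1-(2-bromo-1-methylcyclopropyl)-4-(methoxymethoxy)benzene
Product: 26 3-[4-(methoxymethoxy)phenyl]-3-methylcyclopropene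
Conditions: KOt-Bu, DMSO, rt
Reagents that add atoms: none
Why: Base-induced 1,2-dehydrobromination gives the achiral 3,3-disubstituted cyclopropene as in step 7.

Step 18
Reactants: 26 3-[4-(methoxymethoxy)phenyl]-3-methylcyclopropene; 12 butyl vinyl ether
Product: 27 1-[(1Z,3S)-1-butoxy-3-methylpenta-1,4-dien-3-yl]-4-(methoxymethoxy)benzene
Conditions: Ru(=CH-C6H4-2-Oi-Pr)(I)(ent-L*) (2–5 mol%), 12 (10 equiv), THF, 22 °C
Reagents that add atoms: none
Why: This is the enantioselective ring-opening/cross-metathesis of step 8 run with the mirror-image ligand, so the ruthenium carbene selects the other enantiotopic olefinic carbon and C3 is set with the opposite configuration under catalyst control.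

Step 19
Reactants: 27 1-[(1Z,3S)-1-butoxy-3-methylpenta-1,4-dien-3-yl]-4-(methoxymethoxy)benzene
Product: 29 (3R)-3-[4-(methoxymethoxy)phenyl]-3-methylpent-4-en-1-ol, via pentenal 28 (not isolated)
Conditions: 0.5 M aq HCl, THF, 0 °C; then NaHCO3, NaBH4, MeOH, 0 °C
Reagents that add atoms: water, O
Why: Selective enol ether hydrolysis and in-flask borohydride reduction proceed as in step 9 without touching the stereocentre.

Step 20
Reactants: 29 (3R)-3-[4-(methoxymethoxy)phenyl]-3-methylpent-4-en-1-ol
Product: 30 1-[(3R)-5-iodo-3-methylpent-1-en-3-yl]-4-(methoxymethoxy)benzene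
Conditions: PPh3, I2, imidazole, CH2Cl2, 0 °C → rt
Reagents that add atoms: iodine, II
Why: Appel-type iodination of the primary alcohol proceeds as in step 10.

Step 21
Reactants: 30 1-[(3R)-5-iodo-3-methylpent-1-en-3-yl]-4-(methoxymethoxy)benzene; 5 (1E)-1-iodo-2,6-dimethylhepta-1,5-diene
Product: 32 1-(methoxymethoxy)-4-[(3R,6E)-3,7,11-trimethyldodeca-1,6,10-trien-3-yl]benzene, via alkylzinc iodide 31 (not isolated)
Conditions: Zn dust (activated with BrCH2CH2Br, Me3SiCl), THF, 40 °C; then 5 (1.3 equiv), PdCl2(dppf) (5 mol%), THF, rt → 45 °C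
Reagents that add atoms: none
Why: Zinc insertion and Negishi sp3–sp2 cross-coupling build the C5–C6 bond with retention of the E alkene geometry as in step 11.

Step 22
Reactants: 32 1-(methoxymethoxy)-4-[(3R,6E)-3,7,11-trimethyldodeca-1,6,10-trien-3-yl]benzene
Product: 35 2-(methoxymethoxy)-5-[(3R,6E)-3,7,11-trimethyldodeca-1,6,10-trien-3-yl]phenol, via aryllithium 33 (not isolated), via dimethyl arylboronate 34 (not isolated)
Conditions: n-BuLi (1.3 equiv), THF, 0 °C; B(OMe)3, −78 °C → rt; then 30% H2O2, aq NaOH, 0 °C → rt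
Reagents that add atoms: hydrogen peroxide, OO
Why: MOM-directed ortho-lithiation (the two ortho positions are equivalent), borylation and alkaline peroxide oxidation of the aryl boronate install the C3 hydroxyl regiospecifically, unactivated alkenes being inert to alkaline H2O2.

**Union and deprotection**

Step 23
Reactants: 35 2-(methoxymethoxy)-5-[(3R,6E)-3,7,11-trimethyldodeca-1,6,10-trien-3-yl]phenol; 20 1-iodo-2,3-bis(methoxymethoxy)-5-[(3S,6E)-3,7,11-trimethyldodeca-1,6,10-trien-3-yl]benzene
Product: 36 1,2-bis(methoxymethoxy)-3-{2-(methoxymethoxy)-5-[(3R,6E)-3,7,11-trimethyldodeca-1,6,10-trien-3-yl]phenoxy}-5-[(3S,6E)-3,7,11-trimethyldodeca-1,6,10-trien-3-yl]benzene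
Conditions: CuI (10 mol%), N,N-dimethylglycine (30 mol%), Cs2CO3 (2 equiv), 1,4-dioxane, 90 °C, Ar
Reagents that add atoms: none
Why: Copper-catalysed Ullmann diaryl ether coupling joins the ring A C3 phenoxide to the ring B C5 iodide, the single free OH and the single C–I bond fixing the regiochemistry while MOM ethers, alkenes and both quaternary centres stay untouched.

Step 24
Reactants: 36 tris-MOM diaryl ether
Product: 37 3-{2-hydroxy-5-[(3R,6E)-3,7,11-trimethyldodeca-1,6,10-trien-3-yl]phenoxy}-5-[(3S,6E)-3,7,11-trimethyldodeca-1,6,10-trien-3-yl]benzene-1,2-diol (CNP0296687.1)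
Conditions: HCl (1 M in MeOH), rt → 40 °C, Ar (degassed)
Reagents that add atoms: none
Why: Acid-catalysed acetal methanolysis should remove the three aryl MOM groups as dimethoxymethane under conditions that isolated trisubstituted alkenes tolerate, degassing protecting the air-sensitive catechol.

**Compound list**

1 | 6-methylhept-5-en-2-one | CC(C)=CCCC(C)=O | starting material
2 | diethyl 6-methylhepta-1,5-dien-2-yl phosphate | C=C(CCC=C(C)C)OP(=O)(OCC)OCC | intermediate (not isolated)
3 | 6-methylhept-5-en-1-yne | C#CCCC=C(C)C | intermediate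
4 | [(1E)-2,6-dimethylhepta-1,5-dien-1-yl]dimethylalane | C[Al](C)/C=C(\C)CCC=C(C)C | intermediate (not isolated)
5 | (1E)-1-iodo-2,6-dimethylhepta-1,5-diene | I/C=C(\C)CCC=C(C)C | intermediate
6 | 3′,4′-dihydroxyacetophenone | CC(=O)c1ccc(O)c(O)c1 | starting material
7 | 3′,4′-bis(methoxymethoxy)acetophenone | CC(=O)c1ccc(OCOC)c(OCOC)c1 | intermediate
8 | 1,2-bis(methoxymethoxy)-4-(prop-1-en-2-yl)benzene | C=C(C)c1ccc(OCOC)c(OCOC)c1 | intermediate
9 | 4-(2,2-dibromo-1-methylcyclopropyl)-1,2-bis(methoxymethoxy)benzene (racemic) | CC1(CC1(Br)Br)c1ccc(OCOC)c(OCOC)c1 | intermediate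
10 | 4-(2-bromo-1-methylcyclopropyl)-1,2-bis(methoxymethoxy)benzene (racemic, cis/trans) | CC1(CC1Br)c1ccc(OCOC)c(OCOC)c1 | intermediate
11 | 3-[3,4-bis(methoxymethoxy)phenyl]-3-methylcyclopropene | CC1(C=C1)c1ccc(OCOC)c(OCOC)c1 | intermediate
12 | butyl vinyl ether | C=COCCCC | starting material
13 | 4-[(1Z,3R)-1-butoxy-3-methylpenta-1,4-dien-3-yl]-1,2-bis(methoxymethoxy)benzene | COCOc1ccc(cc1OCOC)[C@](C)(C=C)/C=C\OCCCC | intermediate
14 | (3S)-3-[3,4-bis(methoxymethoxy)phenyl]-3-methylpent-4-enal | COCOc1ccc(cc1OCOC)[C@](C)(C=C)CC=O | intermediate (not isolated)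
15 | (3S)-3-[3,4-bis(methoxymethoxy)phenyl]-3-methylpent-4-en-1-ol | COCOc1ccc(cc1OCOC)[C@](C)(C=C)CCO | intermediate
16 | 4-[(3S)-5-iodo-3-methylpent-1-en-3-yl]-1,2-bis(methoxymethoxy)benzene | COCOc1ccc(cc1OCOC)[C@](C)(C=C)CCI | intermediate
17 | {(3S)-3-[3,4-bis(methoxymethoxy)phenyl]-3-methylpent-4-en-1-yl}zinc iodide | COCOc1ccc(cc1OCOC)[C@](C)(C=C)CC[Zn]I | intermediate (not isolated)
18 | 1,2-bis(methoxymethoxy)-4-[(3S,6E)-3,7,11-trimethyldodeca-1,6,10-trien-3-yl]benzene | COCOc1ccc(cc1OCOC)[C@](C)(C=C)CC/C=C(\C)CCC=C(C)C | intermediate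
19 | {2,3-bis(methoxymethoxy)-5-[(3S,6E)-3,7,11-trimethyldodeca-1,6,10-trien-3-yl]phenyl}lithium | [Li]c1cc(cc(OCOC)c1OCOC)[C@](C)(C=C)CC/C=C(\C)CCC=C(C)C | intermediate (not isolated)
20 | 1-iodo-2,3-bis(methoxymethoxy)-5-[(3S,6E)-3,7,11-trimethyldodeca-1,6,10-trien-3-yl]benzene | Ic1cc(cc(OCOC)c1OCOC)[C@](C)(C=C)CC/C=C(\C)CCC=C(C)C | intermediate
21 | 4′-hydroxyacetophenone | CC(=O)c1ccc(O)cc1 | starting material
22 | 4′-(methoxymethoxy)acetophenone | CC(=O)c1ccc(OCOC)cc1 | intermediate
23 | 1-(methoxymethoxy)-4-(prop-1-en-2-yl)benzene | C=C(C)c1ccc(OCOC)cc1 | intermediate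
24 | 1-(2,2-dibromo-1-methylcyclopropyl)-4-(methoxymethoxy)benzene (racemic) | CC1(CC1(Br)Br)c1ccc(OCOC)cc1 | intermediate
25 | 1-(2-bromo-1-methylcyclopropyl)-4-(methoxymethoxy)benzene (racemic, cis/trans) | CC1(CC1Br)c1ccc(OCOC)cc1 | intermediate
26 | 3-[4-(methoxymethoxy)phenyl]-3-methylcyclopropene | CC1(C=C1)c1ccc(OCOC)cc1 | intermediate
27 | 1-[(1Z,3S)-1-butoxy-3-methylpenta-1,4-dien-3-yl]-4-(methoxymethoxy)benzene | COCOc1ccc(cc1)[C@@](C)(C=C)/C=C\OCCCC | intermediate
28 | (3R)-3-[4-(methoxymethoxy)phenyl]-3-methylpent-4-enal | COCOc1ccc(cc1)[C@@](C)(C=C)CC=O | intermediate (not isolated)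
29 | (3R)-3-[4-(methoxymethoxy)phenyl]-3-methylpent-4-en-1-ol | COCOc1ccc(cc1)[C@@](C)(C=C)CCO | intermediate
30 | 1-[(3R)-5-iodo-3-methylpent-1-en-3-yl]-4-(methoxymethoxy)benzene | COCOc1ccc(cc1)[C@@](C)(C=C)CCI | intermediate
31 | {(3R)-3-[4-(methoxymethoxy)phenyl]-3-methylpent-4-en-1-yl}zinc iodide | COCOc1ccc(cc1)[C@@](C)(C=C)CC[Zn]I | intermediate (not isolated)
32 | 1-(methoxymethoxy)-4-[(3R,6E)-3,7,11-trimethyldodeca-1,6,10-trien-3-yl]benzene | COCOc1ccc(cc1)[C@@](C)(C=C)CC/C=C(\C)CCC=C(C)C | intermediate
33 | {2-(methoxymethoxy)-5-[(3R,6E)-3,7,11-trimethyldodeca-1,6,10-trien-3-yl]phenyl}lithium | [Li]c1cc(ccc1OCOC)[C@@](C)(C=C)CC/C=C(\C)CCC=C(C)C | intermediate (not isolated)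
34 | dimethyl {2-(methoxymethoxy)-5-[(3R,6E)-3,7,11-trimethyldodeca-1,6,10-trien-3-yl]phenyl}boronate | COB(OC)c1cc(ccc1OCOC)[C@@](C)(C=C)CC/C=C(\C)CCC=C(C)C | intermediate (not isolated)
35 | 2-(methoxymethoxy)-5-[(3R,6E)-3,7,11-trimethyldodeca-1,6,10-trien-3-yl]phenol | Oc1cc(ccc1OCOC)[C@@](C)(C=C)CC/C=C(\C)CCC=C(C)C | intermediate
36 | 1,2-bis(methoxymethoxy)-3-{2-(methoxymethoxy)-5-[(3R,6E)-3,7,11-trimethyldodeca-1,6,10-trien-3-yl]phenoxy}-5-[(3S,6E)-3,7,11-trimethyldodeca-1,6,10-trien-3-yl]benzene | C=C[C@@](C)(CC/C=C(\C)CCC=C(C)C)c1ccc(OCOC)c(Oc2cc([C@](C)(C=C)CC/C=C(\C)CCC=C(C)C)cc(OCOC)c2OCOC)c1 | intermediate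
37 | 3-{2-hydroxy-5-[(3R,6E)-3,7,11-trimethyldodeca-1,6,10-trien-3-yl]phenoxy}-5-[(3S,6E)-3,7,11-trimethyldodeca-1,6,10-trien-3-yl]benzene-1,2-diol | C=C[C@@](C)(CC/C=C(\C)CCC=C(C)C)c1ccc(O)c(Oc2cc([C@](C)(C=C)CC/C=C(\C)CCC=C(C)C)cc(O)c2O)c1 | target

**Step count**

Total: 24 steps. Longest linear sequence: 12 steps (steps 3–12, 23 and 24 from 6; the ring A line, steps 13–22, 23 and 24 from 21, is equally long).

**Steps most likely to fail**

1. Step 8 (its mirror-image twin, step 18, shares the risk). The ruthenium carbene may discriminate poorly between the two enantiotopic olefinic carbons of this electron-rich aryl cyclopropene, or may be slowed by the chelating acetal oxygens so that the cyclopropene oligomerises before cross-metathesis turns over. Fallback, setting out from 7 and coming back at 18 (ring B steps 4–11 are bypassed): Horner–Wadsworth–Emmons olefination of 7 with triethyl phosphonoacetate (NaH, THF; E isomer purified) would give ethyl (2E)-3-[3,4-bis(methoxymethoxy)phenyl]but-2-enoate F1. DIBAL-H reduction would give (2E)-3-[3,4-bis(methoxymethoxy)phenyl]but-2-en-1-ol F2, and ClP(O)(OEt)2/pyridine would give its diethyl phosphate, diethyl (2E)-3-[3,4-bis(methoxymethoxy)phenyl]but-2-en-1-yl phosphate F3. In parallel, alane 4 (made as in step 2) would be converted with n-BuLi into lithium butyl[(1E)-2,6-dimethylhepta-1,5-dien-1-yl]dimethylaluminate F4 and opened with oxirane to homogeraniol, (3E)-4,8-dimethylnona-3,7-dien-1-ol F5. CBr4/PPh3 would give (3E)-1-bromo-4,8-dimethylnona-3,7-diene F6, magnesium would give [(3E)-4,8-dimethylnona-3,7-dien-1-yl]magnesium bromide F7, and ZnCl2 (0.5 equiv) would give bis[(3E)-4,8-dimethylnona-3,7-dien-1-yl]zinc F8. Copper-catalysed enantioselective SN2′ allylic alkylation of F3 with F8, using a catalyst formed from (CuOTf)2·C6H6 and an enantiopure sulfonate-bearing imidazolinium salt (NHC precursor), would create the aryl/methyl/vinyl quaternary centre and deliver 18 directly. The ligand antipode would be chosen for the S configuration.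

2. Step 23. Oxidative addition and ligand exchange at copper may be slow with two electron-rich partners that each carry an ortho alkoxy group, so that protodeiodination of 20 and oxidation of the phenoxide compete. Fallback, setting out from 18 and coming back at 36: 18 would be lithiated as in step 12 to 19, trapped with B(OMe)3 to dimethyl {2,3-bis(methoxymethoxy)-5-[(3S,6E)-3,7,11-trimethyldodeca-1,6,10-trien-3-yl]phenyl}boronate F9, and hydrolysed on work-up to {2,3-bis(methoxymethoxy)-5-[(3S,6E)-3,7,11-trimethyldodeca-1,6,10-trien-3-yl]phenyl}boronic acid F10. Chan–Lam–Evans oxidative coupling of F10 with phenol 35 (Cu(OAc)2, pyridine, 4 Å molecular sieves, CH2Cl2, air, rt) would form the same C–O bond at room temperature and give 36.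

3. Step 11. Zinc insertion into the iodide may stall, or the alkylpalladium intermediate may undergo β-hydride elimination and homocoupling instead of cross-coupling. Fallback, setting out from 5 (with 16) and coming back at 18: iodine–lithium exchange on 5 (t-BuLi, 2 equiv, Et2O, −78 °C) would give [(1E)-2,6-dimethylhepta-1,5-dien-1-yl]lithium F11 with retention of geometry. Direct SN2 alkylation of F11 by the primary iodide 16 in THF (−78 °C → rt) would reverse the polarity of the coupling, need no palladium, and give 18.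

**Further compounds**

F1 | step 8 | ethyl (2E)-3-[3,4-bis(methoxymethoxy)phenyl]but-2-enoate | CCOC(=O)/C=C(\C)c1ccc(OCOC)c(OCOC)c1
F2 | step 8 | (2E)-3-[3,4-bis(methoxymethoxy)phenyl]but-2-en-1-ol | OC/C=C(\C)c1ccc(OCOC)c(OCOC)c1
F3 | step 8 | diethyl (2E)-3-[3,4-bis(methoxymethoxy)phenyl]but-2-en-1-yl phosphate | CCOP(=O)(OCC)OC/C=C(\C)c1ccc(OCOC)c(OCOC)c1
F4 | step 8 | lithium butyl[(1E)-2,6-dimethylhepta-1,5-dien-1-yl]dimethylaluminate | [Li+].CCCC[Al-](C)(C)/C=C(\C)CCC=C(C)C
F5 | step 8 | (3E)-4,8-dimethylnona-3,7-dien-1-ol (homogeraniol) | OCC/C=C(\C)CCC=C(C)C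
F6 | step 8 | (3E)-1-bromo-4,8-dimethylnona-3,7-diene | BrCC/C=C(\C)CCC=C(C)C
F7 | step 8 | [(3E)-4,8-dimethylnona-3,7-dien-1-yl]magnesium bromide | Br[Mg]CC/C=C(\C)CCC=C(C)C
F8 | step 8 | bis[(3E)-4,8-dimethylnona-3,7-dien-1-yl]zinc | CC(C)=CCC/C(C)=C/CC[Zn]CC/C=C(\C)CCC=C(C)C
F9 | step 23 | dimethyl {2,3-bis(methoxymethoxy)-5-[(3S,6E)-3,7,11-trimethyldodeca-1,6,10-trien-3-yl]phenyl}boronate | COB(OC)c1cc(cc(OCOC)c1OCOC)[C@](C)(C=C)CC/C=C(\C)CCC=C(C)C
F10 | step 23 | {2,3-bis(methoxymethoxy)-5-[(3S,6E)-3,7,11-trimethyldodeca-1,6,10-trien-3-yl]phenyl}boronic acid | OB(O)c1cc(cc(OCOC)c1OCOC)[C@](C)(C=C)CC/C=C(\C)CCC=C(C)C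
F11 | step 11 | [(1E)-2,6-dimethylhepta-1,5-dien-1-yl]lithium | [Li]/C=C(\C)CCC=C(C)C
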